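The vessel was closed and stirred. Gas held above the liquid fed the nucleophile, of which none was dissolved at the start. The flasks differed in their charge of free base.

| flask | electrophile | free base | gas | time |
|---|---|---|---|---|
| Monday's | 0.050 M | 0.150 M | 2.7 mM (held) | 15 h |
| Thursday's | 0.050 M | 0.200 M | 2.7 mM (held) | 15 h |
| Friday's | 0.050 M | 0.250 M | 2.7 mM (held) | 15 h |

    electrophile + nucleophile → acid set free + target (k1 = 0.00434 /M/s)
    nucleophile + acid set free ⇌ protonated nucleophile, settled at all times (K2 = 4.4 × 10⁵ /M)
    acid set free + free base ⇌ salt of the base (K3 = 13000 /M, k3 = 0.00118 /M/s)
    free base + target → over-reaction product (k4 = 6.56 × 10⁻⁵ /M/s)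
    gas ⇌ nucleophile, rate k5*(csat - [nucleophile]) (k5 = 0.0130 /s, csat = 2.7 mM)

* part of the electrophile that has reacted at the end, Monday's
* part of the electrophile that has reacted at the end, Thursday's
* part of the electrophile that has reacted at the end, Friday's
* what raising the concentration of free base from its lowest to its highest value here does to the part of the electrophile that has reacted (changes below 5 percentage points count as none) (it rises / it falls / no change)

- at the start none of nucleophile is dissolved
- run time (Monday's): 15 h

I began at the short end. The gas step refills nucleophile with a half-life of 53.3 s, while step one alone, at the charged electrophile, would halve it in 0.89 h. The refill was much faster, so I held [nucleophile] at 2.7 mM.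

Then I went to the long end. With its partner held, the electrophile decays pseudo-first-order:

saturation half-life = ln(2) / (0.00434 /M/s × 2.7 mM) = 16.4 h

I call this time, in which [electrophile] halves with [nucleophile] at 2.7 mM, the saturation half-life. For the run of 15 h it gave:

reacted part = 1 − exp(−ln(2) × 15 h / 16.4 h) = 46.9 %

The rate of step one contains no free base. Free base can reach it through acid set free and nucleophile, but on Monday's charge the half-life of acid set free by the forward direction of step three alone is 1.1 h, longer than the half-life of the refill.

The weak link was the held [nucleophile]. I reckoned that each electrophile cost two nucleophile, one into target and one as protonated nucleophile, because the equilibrium constant of step two times 2.7 mM is 1190, which favours the protonated form. The gas had to bring both, so I expected [nucleophile] to sag below 2.7 mM: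

sag at the charge = 2 × 0.00434 /M/s × 0.050 M / 0.0130 /s = 3.34 %

The sag shrinks with [electrophile]. Summed over the run, it takes the sag times the reacted part from the exponent:

loss = 3.34 % × 46.9 % = 0.0157

reacted part = 1 − exp(−(ln(2) × 15 h / 16.4 h − 0.0157)) = 46.1 %

I committed to 46.1 % for Monday's, Thursday's and Friday's.

The forecast gave 46 %, 46 % and 46 % for those flasks, and no change. Its ground was “so the base barely matters”. It used the same sag, so our agreement was no independent check.

The simulation gave 46.0 %, 46.0 % and 46.0 %, and no change, a change of 0 percentage points.

In Monday's flask, 73.6 % of the electrophile was left at 7.50 h, where the saturation half-life gives 72.8 %. Target was made 4.71 times faster than used up at 5.98 h, and 1.88 times at 15.0 h. At 15.0 h, target and over-reaction product stood at 35.0 % and 11.1 % in Monday's flask, and at 29.5 % and 16.6 % in Friday's flask.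

Now Monday's flask read at 25 h. The saturation half-life gives 65.2 %, and with the sag 64.4 %. The computed result was 64.4 %.

The numbers belong to no real substance, and the outcome is calculated.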